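The rate constants are assumed; the rest is arithmetic.

A neighbour charged with a quarter of this J comes at the end; the flask itself goes first.

J 1.8 M; D 120 mM (held); time 2.5 min

    G ⇌ J.E, rate k1*(cs1 - [J.E]) while solid is left; crystals form when [J.E] > cs1 (cs1 = 31 mM, k1 = 0.46 s⁻¹)
    J → L (k2 = 0.0059 s⁻¹)
    D ⇌ E, rate k3*(csat - [E]) (k3 = 0.59 s⁻¹, csat = 120 mM)
    J + E ⇌ J.E (K4 = 4.6 M⁻¹, k4 = 1.2 M⁻¹ s⁻¹)

- amber: doubling the saturation concentration of D, all else as stated
- blue: doubling the transfer coefficient of step 3, all else as stated
- teal: doubling the dissolution coefficient of step 1, all else as stated
- red: doubling the solubility in step 1, all else as stated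

- the J.E and G together standing at 2.5 min, as a percentage of the J charged
- the change that raises the amount of J.E and G together at 2.5 min, in percent of the J charged most ("none" if none brings more than 2 percentage points) (amber / blue / teal / red / none)
- amount of J.E and G together at 2.5 min, in percent of the J charged, after amber

- J.E is meant together with its G
- solid, in amounts per volume of the solution: G
- at the start none of E is dissolved
- run time (flask): 2.5 min

*What do you take for the late run, with crystals standing?* Dissolved J.E at its solubility of 31 mM; this is my assumption for the late run, not for the early one, when it can stand above that.

*And J?* With E at its saturation of 120 mM and binding taken at equilibrium, J follows too. As a fraction of the charge this is 3.12%, the J floor: solubility over equilibrium constant, saturation and charge.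

*So the yield is one minus the floor?* No: J also leaks to L on its way down. At the charge, binding uses E at 2.16 s⁻¹, faster than the transfer coefficient of 0.59 s⁻¹, so gas transfer is the rate-limiting step at first. Dividing the leak by the uptake and integrating down the charge gives 4.10% from binding and 7.50% from transfer, together 11.6%.

*And from the floor?* The leak is first order in J, so with J at the floor for the whole run I reckon about 2.76%.

*Your answer?* 82.5%. Saturation stands in the denominator of the three losses, so doubling it halves them and gives 91.3%. Scoring the four changes the same way, I choose amber.

The forecast gave 82.5% (range 80% to 85%), amber as the best change and 90.7% after it, on the ground that “Doubling csat nearly doubles the uptake rate and halves the residual J”.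

The simulation gives 82.2%, with amber best at a gain of 8.1 percentage points, reaching 90.3%.

At 0.301 min J in the flask enters the forward binding step 12 times as fast as it goes to L. At 2.50 min J reads 2.92% against the floor of 3.12%, and L reads 14.9%. In the neighbour, with 0.45 M of J, the floor rises to 12.5%, higher than in the flask, and with its leaks the reckoning gives 70.5%. Computed, the neighbour holds 11.7% of its J unbound and stands at 70.6%.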